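10.0 s into Saturday's run you read 50.1 % of right-handed substrate and 50.1 % of left-handed substrate, and the two stay level within the scatter to the last reading, although the catalyst is single-handed.

all flasks: left-handed substrate 10 mM; right-handed substrate 10 mM; gas 2.2 mM (held)

|  | precatalyst | remark | time |
|---|---|---|---|
| Saturday's | 11 mol% | run made earlier |  |
| Tuesday's | 23 mol% | run made earlier |  |
| north-west | 15 mol% |  | 2.5 min |
| south-east | 30 mol% |  | 2.5 min |

- Saturday's (time / s: right-handed substrate / %, left-handed substrate / %): 10.0: 50.1, 50.1; 15.0: 49.8, 49.0; 30.0: 48.5, 49.5; 60.0: 48.0, 47.4; 120: 43.9, 43.7
- Tuesday's (time / s: right-handed substrate / %, left-handed substrate / %): 20.0: 49.8, 49.2; 40.0: 48.4, 47.6; 60.0: 47.1, 46.8; 80.0: 45.8, 44.2; 120: 37.6, 37.2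

(scatter of a reading: 1 percentage point)

* the winner by excess of right-handed substrate over left-handed substrate among what is left of the two; "neither" if no more than 2 percentage points parts them (north-west / south-east / neither)
* excess of right-handed substrate over left-handed substrate among what is left of the two at the end, north-west
* excess of right-handed substrate over left-handed substrate among what is left of the two at the end, south-east

- catalyst is single-handed; left-handed substrate and right-handed substrate are mirror images of each other, charged as a racemate, each of them at the stated concentration
- at the start none of the gas is in solution
- an excess is below zero if the other one leads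

Loss accelerates: Tuesday's run has lost 6.10 % at 60.0 s and 25.2 % at 120 s, twice Saturday's loss at that time. So I write minus the logarithm of the fraction left as a constant times loading times time squared. Differentiated, this gives the present loss rate, twice that logarithm over time: 0.00484 s⁻¹ at Tuesday's last reading.

My reckoning supposes that the substrates interconvert. Then the excess, ([right-handed substrate] − [left-handed substrate]) over their sum, follows the present rate, not the accumulated loss. Their ratio I call the lag. Tuesday's last pair gives an excess of 0.535 %, smaller than its scatter of 1.9 percentage points, so the lag of 1.11 s, the excess divided by the present loss rate, is a rough reading.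

Scaled by loading and by time to the end of the run, Tuesday's rate gives me 0.00789 s⁻¹ for south-east and 0.00395 s⁻¹ for north-west. So the lag is the fastest rung. Next comes south-east's loss time, 127 s, far longer than the lag. Slowest is north-west's, 253 s, longer than the 2.5 min of the run. Lag times rate gives me 0.436 % for north-west and 0.872 % for south-east, which are 0.44 points apart, less than the margin, so my call is neither.

The forecast says neither, with 1.2 % for north-west and 3 % for south-east, each higher than mine, and calls the selectivity “barely distinguishable from 1”.

The flask gives neither: 0.465 % in north-west, 0.807 % in south-east.

    left-handed substrate ⇌ right-handed substrate (k = 0.245 s⁻¹)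
    precatalyst → catalyst (k = 0.00916 s⁻¹)
    coupling partner + catalyst + right-handed substrate → catalyst + right-handed product (k = 204 M⁻² s⁻¹)
    gas ⇌ coupling partner, rate k4*(csat - [coupling partner]) (kL = 0.0839 s⁻¹)
    coupling partner + catalyst + left-handed substrate → catalyst + left-handed product (k = 2600 M⁻² s⁻¹)

This is a dynamic kinetic resolution: south-east's product ends with an excess of 85.3 % of left-handed product, while its substrates relax, by their interconversion alone, with a half-life of 1.41 s, shorter than the run. Now cut south-east's precatalyst to 7.5 mol% and keep the time. By my scaling the present rate becomes 0.00197 s⁻¹, the lag gives 0.219 %, and that flask stands at 0.258 %.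

(The numbers in the tables stem from a simulated flask from invented constants, noise included.)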